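**Plan**

1. Ring numbering used throughout: C1 (stereocentre, carries the 6-methylhepta-1,5-dien-2-yl group), C2, C3=C4 (C4 carries CH2OH; E by CIP, so C2 and C5 are cis), C5, C6, C7=C8 (C8 carries CH3), C9, C10, C11=C12 (C12 carries CH3), C13, C14.
2. Enabling feature: the Z alkene C7=C8 holds its ring neighbours C6 and C9 cis, so it is the 1,4-dihydro form of an s-cis diene C6=C7–C8=C9 in the fourteen-membered ring. The retrosynthesis removes two hydrogens from C6/C9 and cuts the diene at the sp2–sp2 bond C7–C8, giving an open-chain bis(E-alkenyl iodide).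
3. Further cuts: both C–I bonds back to alkynes (terminal C6≡C7, methyl-capped C8≡C9), C3=C4 (Wittig), C9–C10 (alkynyl–allyl coupling), C11=C12 (Horner–Wadsworth–Emmons) and the side-chain CH2–CH2 bond (allyl anion plus prenyl bromide). C3 and C12 are then the aldehyde and methyl ketone from opening the ring alkene of (R)-limonene.
4. Forward order: limonene, protected 1,2-diol, side-chain prenylation, glycol cleavage, the C12-to-C8 arm, the C3-to-C7 arm, double hydrozirconation–iodination, macrocyclisation (the only ring), 1,4-hydrogenation, desilylation.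
5. Stereochemistry: C1 (R) is C4 of (R)-limonene and is never touched. 3E and 11E come from the two carbonyl olefinations, the alkenyl iodide geometries from syn-hydrozirconation, and 7Z from 1,4-addition of H2 to the s-cis diene.

Key step: step 15

Remark: the target SMILES is read as R at C1; the substituent priority order at this carbon is the same in (R)-limonene and in every intermediate, so the descriptor stays R throughout.

**Route**

Step 1
Reactants: 1 (R)-limonene
Product: 3 (1S,2S,4R)-limonene-1,2-diol, via limonene 1,2-oxide 2 (not isolated)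
Conditions: mCPBA (1.0 equiv), CH2Cl2, 0 °C; then 0.1 M H2SO4, THF/H2O, 0 °C to rt
Reagents that add atoms: mCPBA, OOC(=O)c1cccc(Cl)c1; water, O
Why: Prilezhaev epoxidation takes the electron-rich trisubstituted ring alkene in preference to the isopropenyl group, and acid hydrolysis opens both epoxide diastereomers trans-diaxially (Fürst–Plattner) to the same diol, whose two new carbinol centres are erased again in step 4.

Step 2
Reactants: 3 (1S,2S,4R)-limonene-1,2-diol
Product: 4 acetonide of diol 3
Conditions: 2-methoxypropene, PPTS (cat.), CH2Cl2, 0 °C to rt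
Reagents that add atoms: 2-methoxypropene, COC(C)=C
Why: Acid-catalysed ketalisation with an enol ether masks the glycol as a base-stable dioxolane, and trans-cyclohexane-1,2-diols are known to give the trans-fused acetonide after ring inversion to the diequatorial diol.

Step 3
Reactants: 4 acetonide of diol 3; 5 prenyl bromide
Product: 7 acetonide of (1S,2S,4R)-1-methyl-4-(6-methylhepta-1,5-dien-2-yl)cyclohexane-1,2-diol, via allyllithium 6 (not isolated)
Conditions: n-BuLi, TMEDA, hexane, 0 °C to rt; then 5, THF, −78 °C to rt
Reagents that add atoms: none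
Why: Allylic metalation of the isopropenyl methyl group (the deprotonation known for limonene itself) gives a symmetrical 2-substituted allyllithium whose two termini are equivalent, and SN2 alkylation at the primary carbon of prenyl bromide completes the side chain while the allylic methine stereocentre is left untouched.

Step 4
Reactants: 7 prenylated acetonide
Product: 9 (3R)-3-(6-methylhepta-1,5-dien-2-yl)-6-oxoheptanal, via prenylated diol 8 (not isolated)
Conditions: H5IO6 (3 equiv), THF/H2O, 0 °C to rt
Reagents that add atoms: none
Why: Periodic acid is acidic enough to hydrolyse the strained trans-fused acetonide and then cleaves the liberated glycol (Malaprade reaction) to the methyl ketone and the aldehyde, the isolated alkenes being inert to periodate.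

Step 5
Reactants: 9 keto aldehyde
Product: 10 (5R)-7,7-dimethoxy-5-(6-methylhepta-1,5-dien-2-yl)heptan-2-one
Conditions: HC(OMe)3, CeCl3·7H2O (cat.), MeOH, 0 °C to rt
Reagents that add atoms: methanol, CO; trimethyl orthoformate, COC(OC)OC
Why: Cerium-catalysed acetalisation with trimethyl orthoformate in methanol discriminates kinetically between an aldehyde and a ketone, so only the aldehyde is masked.

Step 6
Reactants: 10 keto acetal; 11 triethyl phosphonoacetate
Product: 12 ethyl (2E,6R)-8,8-dimethoxy-3-methyl-6-(6-methylhepta-1,5-dien-2-yl)oct-2-enoate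
Conditions: NaH, 11, THF, 0 to 50 °C; chromatographic removal of the 2Z isomer
Reagents that add atoms: none
Why: Horner–Wadsworth–Emmons olefination of the methyl ketone places the ester anti to the larger alkyl branch, so the 2E enoate (the future 11E alkene C11=C12) should predominate and the minor Z isomer is separable at this ester stage.

Step 7
Reactants: 12 E enoate
Product: 13 (2E,6R)-8,8-dimethoxy-3-methyl-6-(6-methylhepta-1,5-dien-2-yl)oct-2-en-1-ol
Conditions: i-Bu2AlH, CH2Cl2, −78 °C
Reagents that add atoms: none
Why: 1,2-Reduction of an α,β-unsaturated ester by i-Bu2AlH at low temperature gives the allylic alcohol without touching the acetal or the alkenes.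

Step 8
Reactants: 13 allylic alcohol
Product: 15 (2E,6R)-1-bromo-8,8-dimethoxy-3-methyl-6-(6-methylhepta-1,5-dien-2-yl)oct-2-ene, via mesylate 14 (not isolated)
Conditions: MsCl, Et3N, THF, −40 °C; then LiBr, THF, 0 °C
Reagents that add atoms: LiBr, [Li+].[Br-]
Why: Mesylation followed by SN2 displacement with bromide under non-acidic conditions gives the primary allylic bromide without allylic transposition, loss of alkene geometry or acetal cleavage.

Step 9
Reactants: 15 allylic bromide; 16 prop-1-yn-1-ylmagnesium bromide
Product: 18 (3R,6E)-6-methyl-3-(6-methylhepta-1,5-dien-2-yl)undec-6-en-9-ynal, via enyne acetal 17 (not isolated)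
Conditions: 16, CuI (10 mol %), THF, 0 to 50 °C; then 1 M HCl, THF, rt
Reagents that add atoms: water, O
Why: Copper-catalysed SN2 coupling of an alkynyl Grignard reagent with a primary allylic bromide whose γ-carbon is fully substituted forms the C9–C10 bond of the skipped enyne, and the acidic work-up hydrolyses the dimethyl acetal to the aldehyde.

Step 10
Reactants: 19 ethyl (triphenylphosphoranylidene)acetate; 20 propargyl bromide
Product: 22 ethyl 2-(triphenylphosphoranylidene)pent-4-ynoate, via phosphonium bromide 21 (not isolated)
Conditions: 19 (2 equiv), 20, EtOAc, reflux; filtration of the precipitated salt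
Reagents that add atoms: none
Why: C-Alkylation of an ester-stabilised ylide by a reactive propargylic bromide followed by transylidation with a second equivalent of the ylide is the standard preparation of α-substituted stabilised Wittig reagents.

Step 11
Reactants: 18 enyne aldehyde; 22 propargyl-substituted ylide
Product: 23 ethyl (2E,5R,8E)-8-methyl-5-(6-methylhepta-1,5-dien-2-yl)-2-(prop-2-yn-1-yl)trideca-2,8-dien-11-ynoate
Conditions: 22, toluene, 80 °C
Reagents that add atoms: none
Why: Wittig olefination with an α-substituted ester-stabilised ylide is thermodynamically controlled and gives the E trisubstituted enoate, with the ester trans to C2 and the propargyl group (future C5) cis to C2, as C3=C4 of the ring requires.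

Step 12
Reactants: 23 dienyne ester
Product: 24 (2E,5R,8E)-8-methyl-5-(6-methylhepta-1,5-dien-2-yl)-2-(prop-2-yn-1-yl)trideca-2,8-dien-11-yn-1-ol
Conditions: i-Bu2AlH, CH2Cl2, −78 °C
Reagents that add atoms: none
Why: 1,2-Reduction of the enoate with i-Bu2AlH at −78 °C gives the allylic alcohol with retention of alkene geometry, both alkynes being inert at this temperature.

Step 13
Reactants: 24 dienyne alcohol
Product: 25 tert-butyldimethylsilyl ether of 24
Conditions: TBSCl, imidazole, CH2Cl2, rt
Reagents that add atoms: TBSCl, CC(C)(C)[Si](C)(C)Cl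
Why: Imidazole-promoted silylation of the primary allylic alcohol protects the hydroxyl group from the zirconium hydride of step 14 and the organometallic steps that follow.

Step 14
Reactants: 25 silyl ether
Product: 27 bis(E-alkenyl iodide) (iodine on C7 and on C8), via bis(alkenylzirconocene) 26 (not isolated)
Conditions: Cp2Zr(H)Cl (3 equiv), THF, rt then 45 °C; then I2, THF, 0 °C
Reagents that add atoms: iodine, [I][I]
Why: Hydrozirconation is a syn addition that places zirconium on the terminal carbon of the 1-alkyne and, after equilibration with excess reagent, on the less hindered methyl-bearing carbon of the 2-alkyne, and iodinolysis of both C–Zr bonds with retention should give the E iodides at C7 and C8.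

Step 15
Reactants: 27 bis(E-alkenyl iodide)
Product: 29 macrocyclic 6E,8E-diene silyl ether, via iodo stannane 28 (not isolated)
Conditions: Pd(PPh3)4 (20 mol %), Me3SnSnMe3 (1.2 equiv), toluene (0.002 M), 90 °C, degassed
Reagents that add atoms: none
Why: Zerovalent palladium inserts first into the unhindered terminal C7–I bond and Me3SnSnMe3 converts the alkenylpalladium iodide into alkenylstannane 28; a second oxidative addition into the hindered C8–I bond is followed by intramolecular tin-to-palladium transmetalation and reductive elimination, which forms C7–C8. The closest known reaction type is the Stille–Kelly coupling (ditin-mediated intramolecular union of two sp2 halides) combined with Stille macrocyclisation to 1,3-dienes. The fourteen-membered ring closes by reductive elimination from a cis-dialkenylpalladium that already carries both chain ends, a macrocyclic sp2–sp2 coupling helped by the three rigid alkene units of the tether and not subject to Baldwin-type constraints. No stereocentre is created; oxidative addition, transmetalation and reductive elimination all retain alkenyl geometry, so the product should be the 6E,8E diene with C5 and C10 on the outside of its s-cis form, as step 16 requires. The step needs ring closure to win over oligomerisation and over stannylation of both ends; this is secured by high dilution, a near-stoichiometric charge of ditin and the large rate difference between the terminal iodide and the 1,1-disubstituted one, so that one terminus becomes the nucleophile while the other remains the electrophile.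

Step 16
Reactants: 29 macrocyclic diene silyl ether
Product: 30 silyl ether of the target ((1R,3E,7Z,11E)-triene)
Conditions: H2 (50 atm), (η6-naphthalene)Cr(CO)3 (20 mol %), acetone, 25 °C
Reagents that add atoms: none
Why: The arene–Cr(CO)3 catalyst binds only a conjugated diene that can become s-cis and delivers both hydrogens to its termini C6 and C9 (1,4-hydrogenation), so the new C7=C8 alkene should be Z with C6 and C9 cis while the isolated alkenes and the allylic silyl ether stay untouched.

Step 17
Reactants: 30 silyl ether of the target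
Product: 31 CNP0217603.1
Conditions: Bu4NF, THF, 0 °C to rt
Reagents that add atoms: none
Why: Fluoride-induced cleavage of the Si–O bond (desilylation) frees the primary allylic alcohol under conditions that leave the skipped polyene unchanged.

**Compound list**

1 | (R)-(+)-limonene, (4R)-1-methyl-4-(prop-1-en-2-yl)cyclohex-1-ene | CC1=CC[C@@H](CC1)C(C)=C | starting material
2 | (4R)-limonene 1,2-oxide, mixture of cis and trans epoxides | CC12OC1C[C@@H](CC2)C(C)=C | intermediate
3 | (1S,2S,4R)-1-methyl-4-(prop-1-en-2-yl)cyclohexane-1,2-diol (trans-diaxial limonene-1,2-diol) | C[C@@]1(O)[C@@H](O)C[C@@H](CC1)C(C)=C | intermediate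
4 | acetonide of 3 (trans-fused 2,2-dimethyl-1,3-dioxolane across C1/C2 of the cyclohexane, isopropenyl group at C4 unchanged) | C[C@@]12OC(C)(C)O[C@H]1C[C@@H](CC2)C(C)=C | intermediate
5 | prenyl bromide, 1-bromo-3-methylbut-2-ene | CC(C)=CCBr | starting material
6 | allyllithium from 4 (lithium on the former isopropenyl methyl carbon) | C[C@@]12OC(C)(C)O[C@H]1C[C@@H](CC2)C(=C)C[Li] | intermediate
7 | acetonide of (1S,2S,4R)-1-methyl-4-(6-methylhepta-1,5-dien-2-yl)cyclohexane-1,2-diol | C[C@@]12OC(C)(C)O[C@H]1C[C@@H](CC2)C(=C)CCC=C(C)C | intermediate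
8 | (1S,2S,4R)-1-methyl-4-(6-methylhepta-1,5-dien-2-yl)cyclohexane-1,2-diol | C[C@@]1(O)[C@@H](O)C[C@@H](CC1)C(=C)CCC=C(C)C | intermediate
9 | (3R)-3-(6-methylhepta-1,5-dien-2-yl)-6-oxoheptanal | CC(=O)CC[C@H](CC=O)C(=C)CCC=C(C)C | intermediate
10 | (5R)-7,7-dimethoxy-5-(6-methylhepta-1,5-dien-2-yl)heptan-2-one | CC(=O)CC[C@H](CC(OC)OC)C(=C)CCC=C(C)C | intermediate
11 | triethyl phosphonoacetate | CCOC(=O)CP(=O)(OCC)OCC | starting material
12 | ethyl (2E,6R)-8,8-dimethoxy-3-methyl-6-(6-methylhepta-1,5-dien-2-yl)oct-2-enoate | CCOC(=O)/C=C(\C)CC[C@H](CC(OC)OC)C(=C)CCC=C(C)C | intermediate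
13 | (2E,6R)-8,8-dimethoxy-3-methyl-6-(6-methylhepta-1,5-dien-2-yl)oct-2-en-1-ol | OC/C=C(\C)CC[C@H](CC(OC)OC)C(=C)CCC=C(C)C | intermediate
14 | methanesulfonate of 13 | CS(=O)(=O)OC/C=C(\C)CC[C@H](CC(OC)OC)C(=C)CCC=C(C)C | intermediate
15 | (2E,6R)-1-bromo-8,8-dimethoxy-3-methyl-6-(6-methylhepta-1,5-dien-2-yl)oct-2-ene | BrC/C=C(\C)CC[C@H](CC(OC)OC)C(=C)CCC=C(C)C | intermediate
16 | prop-1-yn-1-ylmagnesium bromide | CC#C[Mg]Br | starting material
17 | (3R,6E)-1,1-dimethoxy-6-methyl-3-(6-methylhepta-1,5-dien-2-yl)undec-6-en-9-yne | CC#CC/C=C(\C)CC[C@H](CC(OC)OC)C(=C)CCC=C(C)C | intermediate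
18 | (3R,6E)-6-methyl-3-(6-methylhepta-1,5-dien-2-yl)undec-6-en-9-ynal | CC#CC/C=C(\C)CC[C@H](CC=O)C(=C)CCC=C(C)C | intermediate
19 | ethyl (triphenylphosphoranylidene)acetate | CCOC(=O)C=P(c1ccccc1)(c1ccccc1)c1ccccc1 | starting material
20 | propargyl bromide, 3-bromoprop-1-yne | C#CCBr | starting material
21 | (1-ethoxy-1-oxopent-4-yn-2-yl)triphenylphosphonium bromide | CCOC(=O)C(CC#C)[P+](c1ccccc1)(c1ccccc1)c1ccccc1.[Br-] | intermediate
22 | ethyl 2-(triphenylphosphoranylidene)pent-4-ynoate | CCOC(=O)C(CC#C)=P(c1ccccc1)(c1ccccc1)c1ccccc1 | intermediate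
23 | ethyl (2E,5R,8E)-8-methyl-5-(6-methylhepta-1,5-dien-2-yl)-2-(prop-2-yn-1-yl)trideca-2,8-dien-11-ynoate | CC#CC/C=C(\C)CC[C@H](C/C=C(/C(=O)OCC)CC#C)C(=C)CCC=C(C)C | intermediate
24 | (2E,5R,8E)-8-methyl-5-(6-methylhepta-1,5-dien-2-yl)-2-(prop-2-yn-1-yl)trideca-2,8-dien-11-yn-1-ol | CC#CC/C=C(\C)CC[C@H](C/C=C(/CO)CC#C)C(=C)CCC=C(C)C | intermediate
25 | tert-butyldimethylsilyl ether of 24 | CC#CC/C=C(\C)CC[C@H](C/C=C(/CO[Si](C)(C)C(C)(C)C)CC#C)C(=C)CCC=C(C)C | intermediate
26 | bis(alkenylzirconocene chloride) from 25: E-alkenyl–ZrCp2Cl at C7 (terminal) and at C8 (methyl-bearing carbon) | C/C(=C\C/C=C(\C)CC[C@H](C/C=C(/CO[Si](C)(C)C(C)(C)C)C/C=C/[Zr](Cl)(C1C=CC=C1)C1C=CC=C1)C(=C)CCC=C(C)C)[Zr](Cl)(C1C=CC=C1)C1C=CC=C1 | intermediate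
27 | tert-butyldimethylsilyl ether of (2E,5R,8E,11E)-12-iodo-2-[(2E)-3-iodoprop-2-en-1-yl]-8-methyl-5-(6-methylhepta-1,5-dien-2-yl)trideca-2,8,11-trien-1-ol | C/C(I)=C\C/C=C(\C)CC[C@H](C/C=C(/CO[Si](C)(C)C(C)(C)C)C/C=C/I)C(=C)CCC=C(C)C | intermediate
28 | 27 with the terminal (C7) iodide replaced by trimethylstannyl | C/C(I)=C\C/C=C(\C)CC[C@H](C/C=C(/CO[Si](C)(C)C(C)(C)C)C/C=C/[Sn](C)(C)C)C(=C)CCC=C(C)C | intermediate
29 | (1R,3E,6E,8E,11E)-4-[(tert-butyldimethylsilyloxy)methyl]-8,12-dimethyl-1-(6-methylhepta-1,5-dien-2-yl)cyclotetradeca-3,6,8,11-tetraene (ring numbering of the plan) | C=C(CCC=C(C)C)[C@H]1C/C=C(/CO[Si](C)(C)C(C)(C)C)C/C=C/C(C)=C/C/C=C(\C)CC1 | intermediate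
30 | (1R,3E,7Z,11E)-4-[(tert-butyldimethylsilyloxy)methyl]-8,12-dimethyl-1-(6-methylhepta-1,5-dien-2-yl)cyclotetradeca-3,7,11-triene | C=C(CCC=C(C)C)[C@H]1C/C=C(/CO[Si](C)(C)C(C)(C)C)CC/C=C(/C)CC/C=C(\C)CC1 | intermediate
31 | CNP0217603.1, (1R,3E,7Z,11E)-4-(hydroxymethyl)-8,12-dimethyl-1-(6-methylhepta-1,5-dien-2-yl)cyclotetradeca-3,7,11-triene | C=C(CCC=C(C)C)[C@H]1C/C=C(/CO)CC/C=C(/C)CC/C=C(\C)CC1 | target

**Step count and risks**

Total: 17 steps. Longest linear sequence: 16 steps (steps 1 to 9 and 11 to 17); step 10 is a one-step side branch.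

Most likely to fail, first: step 15. After the first stannylation, the macrocyclic transmetalation at the hindered C8–palladium centre is slow. It can be outrun by stannylation of the second iodide, by methyl transfer from tin, or by coupling between two molecules, so open-chain and oligomeric material would form instead of the ring. The fallback separates the two events and takes palladium out of the ring closure. It sets out from bis(alkenyl iodide) 27: the stannylation with Pd(PPh3)4 and Me3SnSnMe3 is run at lower temperature and stopped once the terminal iodide has reacted, and iodo stannane 28 is isolated. Stannane 28 is then cyclised by the copper-mediated Stille-type coupling of an alkenylstannane with an alkenyl iodide, using copper thiophene-2-carboxylate (monovalent copper) in NMP at room temperature under high dilution. This returns to the route at macrocycle 29.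

Second: step 14. Zirconium may migrate incompletely to the methyl-bearing carbon of the 2-alkyne, leaving a regioisomeric iodide. The forcing conditions needed for that migration may also hydrozirconate the 1,1-disubstituted side-chain alkene while a second alkyne and the silyl ether compete for the reagent. The fallback uncouples the two hydrometalations and moves the demanding one to a simple early intermediate.
- It sets out from allylic bromide 15. The coupling of step 9 is worked up with aqueous NH4Cl so that enyne acetal 17 is isolated.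
- Thermodynamic hydrozirconation of 17 with Cp2Zr(H)Cl gives the alkenylzirconocene F1, and iodine converts it into the iodo acetal F2, from which any regioisomer is removed by chromatography.
- Aqueous HCl in THF gives the iodo aldehyde F3, Wittig olefination with ylide 22 the iodo ester F4, i-Bu2AlH at −78 °C the iodo alcohol F5, and TBSCl with imidazole the iodo silyl ether F6.
- The terminal alkyne of F6 is hydrozirconated with about one equivalent of Cp2Zr(H)Cl at room temperature, where the side-chain alkene is inert, to the alkenylzirconocene F7. Iodine then returns to the route at bis(alkenyl iodide) 27.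

Third: step 3. Deprotonation next to oxygen in the dioxolane, with fragmentation, can compete with allylic metalation, and the allyl anion can attack the tertiary end of prenyl bromide or undergo halogen–metal exchange, so conversion to the linear side chain may be poor. The fallback builds the same CH2–CH2 bond with the polarity reversed and without a strong base on the acetonide.
- It sets out from acetonide 4. Selenium-catalysed allylic chlorination (N-chlorosuccinimide, cat. PhSeCl, CH2Cl2) gives the allylic chloride F8.
- Prenyl phenyl sulfone F9, made from prenyl bromide 5 and PhSO2Na in DMF, is deprotonated with n-BuLi at −78 °C and alkylated with F8 to the sulfone F10.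
- Reductive desulfonylation with PdCl2(dppp) and LiBHEt3 in THF, without migration of the prenyl alkene, returns to the route at prenylated acetonide 7.

Further compounds
F0 | step 15 | none | none
F1 | step 14 | alkenylzirconocene chloride from enyne acetal 17 (zirconium on the methyl-bearing alkyne carbon, formed in the flask) | C/C(=C\C/C=C(\C)CC[C@H](CC(OC)OC)C(=C)CCC=C(C)C)[Zr](Cl)(C1C=CC=C1)C1C=CC=C1
F2 | step 14 | (2E,5E,9R)-2-iodo-11,11-dimethoxy-6-methyl-9-(6-methylhepta-1,5-dien-2-yl)undeca-2,5-diene | C/C(I)=C\C/C=C(\C)CC[C@H](CC(OC)OC)C(=C)CCC=C(C)C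
F3 | step 14 | (3R,6E,9E)-10-iodo-6-methyl-3-(6-methylhepta-1,5-dien-2-yl)undeca-6,9-dienal | C/C(I)=C\C/C=C(\C)CC[C@H](CC=O)C(=C)CCC=C(C)C
F4 | step 14 | ethyl (2E,5R,8E,11E)-12-iodo-8-methyl-5-(6-methylhepta-1,5-dien-2-yl)-2-(prop-2-yn-1-yl)trideca-2,8,11-trienoate | C/C(I)=C\C/C=C(\C)CC[C@H](C/C=C(/C(=O)OCC)CC#C)C(=C)CCC=C(C)C
F5 | step 14 | (2E,5R,8E,11E)-12-iodo-8-methyl-5-(6-methylhepta-1,5-dien-2-yl)-2-(prop-2-yn-1-yl)trideca-2,8,11-trien-1-ol | C/C(I)=C\C/C=C(\C)CC[C@H](C/C=C(/CO)CC#C)C(=C)CCC=C(C)C
F6 | step 14 | tert-butyldimethylsilyl ether of F5 | C/C(I)=C\C/C=C(\C)CC[C@H](C/C=C(/CO[Si](C)(C)C(C)(C)C)CC#C)C(=C)CCC=C(C)C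
F7 | step 14 | terminal E-alkenylzirconocene chloride from F6 (formed in the flask) | C/C(I)=C\C/C=C(\C)CC[C@H](C/C=C(/CO[Si](C)(C)C(C)(C)C)C/C=C/[Zr](Cl)(C1C=CC=C1)C1C=CC=C1)C(=C)CCC=C(C)C
F8 | step 3 | allylic chloride from acetonide 4 (3-chloroprop-1-en-2-yl group in place of isopropenyl) | C[C@@]12OC(C)(C)O[C@H]1C[C@@H](CC2)C(=C)CCl
F9 | step 3 | prenyl phenyl sulfone, [(3-methylbut-2-en-1-yl)sulfonyl]benzene | CC(C)=CCS(=O)(=O)c1ccccc1
F10 | step 3 | sulfone from F8 and F9 (phenylsulfonyl group on the side-chain carbon next to the prenyl alkene, mixture of epimers at that carbon) | C[C@@]12OC(C)(C)O[C@H]1C[C@@H](CC2)C(=C)CC(C=C(C)C)S(=O)(=O)c1ccccc1
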